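**Retrosynthetic overview** (atom numbers are those of the target: ring A = C1–C6 with C1 = C(CH3)=, C4 = CHBr, C5 = C(CH3)2, C6 = spiro carbon; ring B = C6–C11 with C8 = CHBr, C9 = C(CH3)Cl)
- Key disconnection: C4–C5 and C1–C6 together. Ring A splits into a C5 aldehyde (C4 = CHO, C1 = silicon-bearing carbon of a (Z)-vinylsilane, C1 methyl in place) and the tetrasubstituted C5=C6 alkene of a halogenated p-menth-4(8)-ene that already is ring B.
- Enabling feature: the contiguous quaternary pair C5/C6 shared by rings A and B is the isopropylidene double bond of a terpinolene-type ring B. Its exocyclic carbon C5 takes the carbonyl carbon C4, and the resulting C6 cation is closed by C1, so ring A forms as a cyclohex-3-enol with C1=C2 fixed by silicon.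
- Ring order: ring B first, from (R)-limonene. Its ring stereocentre (the later C6) sets C8 and C9 by trans-diaxial bromochlorination and is then erased by moving the double bond to C5=C6. Ring A and the spiro centre follow in the key step.
- Endgame at C4 only: both carbinol epimers to one ketone, catalyst-controlled reduction, bromide by substitution with inversion.

Key step: step 5

Remark: compound names carry their own IUPAC locants; atom numbers in the Why lines are those of the target as defined above.

Step 1
Reactants: 1 (R)-(+)-limonene [(4R)-1-methyl-4-(prop-1-en-2-yl)cyclohex-1-ene]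
Product: 2 (1S,2S,4R)-2-bromo-1-chloro-1-methyl-4-(prop-1-en-2-yl)cyclohexane
Conditions: NBS (1.05 equiv), HCl (1.0 equiv, 2 M in Et2O), CH2Cl2, −78 °C
Reagents that add atoms: N-bromosuccinimide, O=C1CCC(=O)N1Br; hydrogen chloride, Cl
Why: Electrophilic anti bromochlorination with BrCl made in the flask: the trisubstituted ring alkene should react before the isopropenyl group, and chloride should open the bromonium ion at the tertiary carbon in the trans-diaxial sense (Fürst–Plattner rule) with the isopropenyl group equatorial, which sets C9 (S) and C8 (S) from the existing (R) centre, as in the trans-diaxial bromohydrin formation of limonene.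

Step 2
Reactants: 2 (1S,2S,4R)-2-bromo-1-chloro-1-methyl-4-(prop-1-en-2-yl)cyclohexane
Product: 3 (1S,2S)-2-bromo-1-chloro-1-methyl-4-(propan-2-ylidene)cyclohexane
Conditions: Co(salen*)Cl [salen* = N,N'-bis(3,5-di-tert-butylsalicylidene)-1,2-cyclohexanediamine dianion] (3 mol %), PhSiH3 (6 mol %), benzene, 22 °C
Reagents that add atoms: none
Why: Cobalt-hydride hydrogen-atom-transfer alkene isomerization: H-atom addition to the CH2 terminus gives the tertiary radical at C5, which loses the neighbouring ring methine hydrogen to give the tetrasubstituted C5=C6 alkene, which should be too hindered to react further; the stereocentre used in step 1 is erased on purpose and C8/C9 are not touched.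

Step 3
Reactants: 4 pent-3-yn-1-ol
Product: 5 (3Z)-4-(triethylsilyl)pent-3-en-1-ol
Conditions: Et3SiH (1.2 equiv), [Cp*Ru(MeCN)3]PF6 (2 mol %), CH2Cl2, 0 to 22 °C
Reagents that add atoms: triethylsilane, CC[SiH](CC)CC
Why: Ruthenium-catalysed trans-hydrosilylation of an internal alkyne: anti addition of Si–H with silicon at the methyl-bearing alkyne carbon remote from the hydroxyl should give the (Z)-vinylsilane, in which silicon is cis to the CH2CH2OH chain as the later ipso substitution requires.

Step 4
Reactants: 5 (3Z)-4-(triethylsilyl)pent-3-en-1-ol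
Product: 6 (3Z)-4-(triethylsilyl)pent-3-enal
Conditions: Dess–Martin periodinane, pyridine, CH2Cl2, 0 °C; used at once
Reagents that add atoms: none
Why: Dess–Martin oxidation of the primary alcohol under buffered, non-basic conditions, which should leave the β,γ-double bond and the vinylsilane in place.

Step 5
Reactants: 3 (1S,2S)-2-bromo-1-chloro-1-methyl-4-(propan-2-ylidene)cyclohexane; 6 (3Z)-4-(triethylsilyl)pent-3-enal
Product: 8 (6S,8S,9S)-8-bromo-9-chloro-1,1,5,9-tetramethylspiro[5.5]undec-4-en-2-ol (both C2 epimers; C2 of this name is C4 of the target), via triethylsilyl ether 7 (not isolated)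
Conditions: Et3SiNTf2 (10 mol %), CH2Cl2, −78 to −30 °C, 6 added slowly; then HF·pyridine, THF, 0 °C
Reagents that add atoms: none
Why: Proposed new method: the silyl Lewis acid should silylate the aldehyde oxygen of 6, the electron-rich tetrasubstituted alkene of 3 should add to the silyloxocarbenium ion through its exocyclic carbon (Prins addition, C4–C5), and the tertiary cation at C6 should then be captured by the silicon-bearing carbon of the (Z)-vinylsilane (ipso attack, C1–C6) with loss of Et3Si+, which both places the C1=C2 bond and regenerates the catalyst. The closest known reaction types are the silyl-Lewis-acid-catalysed carbonyl-ene/Prins addition of aldehydes to alkenes and the vinylsilane-terminated cation–olefin spirocyclization; their merger into an intermolecular annulation of a tetrasubstituted alkene is the new part. Ring A closes in a 6-endo-trig cation–olefin cyclization through a chair. The spiro centre C6 is controlled by ring B: C1 should enter axially and anti to the C8 bromine through the chair with equatorial Br and Cl, the only approach in which the bulky C5 becomes equatorial and neither C1 nor C5 meets the bromine in a syn-axial contact. C4 is not controlled (aldehyde face, remote from ring B), so both carbinol epimers are expected and are converged in steps 6 and 7. The step needs the first bond to form at C5 and not at C6, which the substrate should secure because axial approach to C6 is blocked by the axial C8 bromine of the ground-state chair while C5 is open on both faces, and it needs ring closure to outrun proton loss, which the non-basic NTf2 counter-ion, the silylated oxygen and the six-membered intramolecular trap should secure.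

Step 6
Reactants: 8 (6S,8S,9S)-8-bromo-9-chloro-1,1,5,9-tetramethylspiro[5.5]undec-4-en-2-ol (both C2 epimers)
Product: 9 (6S,8S,9S)-8-bromo-9-chloro-1,1,5,9-tetramethylspiro[5.5]undec-4-en-2-one
Conditions: Dess–Martin periodinane, pyridine, CH2Cl2, 0 to 22 °C
Reagents that add atoms: none
Why: Dess–Martin oxidation of the hindered secondary alcohol; both C4 epimers give the same ketone, and the buffered neutral medium should keep the C1=C2 bond out of conjugation.

Step 7
Reactants: 9 (6S,8S,9S)-8-bromo-9-chloro-1,1,5,9-tetramethylspiro[5.5]undec-4-en-2-one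
Product: 10 (2S,6S,8S,9S)-8-bromo-9-chloro-1,1,5,9-tetramethylspiro[5.5]undec-4-en-2-ol
Conditions: (R)-2-methyl-CBS-oxazaborolidine (20 mol %), BH3·SMe2 (1.0 equiv), toluene, −20 °C
Reagents that add atoms: none
Why: Corey–Bakshi–Shibata reduction: the ketone is flanked by the quaternary C5 (large) and the C3 methylene (small), so the (R)-oxazaborolidine should deliver hydride to the face that gives the (S)-alcohol at C4 under catalyst control, independent of the remote centres.

Step 8
Reactants: 10 (2S,6S,8S,9S)-8-bromo-9-chloro-1,1,5,9-tetramethylspiro[5.5]undec-4-en-2-ol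
Product: 11 (4R,6S,8S,9S)-4,8-dibromo-9-chloro-1,5,5,9-tetramethylspiro[5.5]undec-1-ene
Conditions: CBr4 (2 equiv), P(n-C8H17)3 (2 equiv), toluene, 70 °C
Reagents that add atoms: carbon tetrabromide, BrC(Br)(Br)Br
Why: Appel reaction: the oxyphosphonium ion should be displaced by bromide in an SN2 step with inversion, (S)-alcohol to (R)-bromide at C4, under neutral conditions chosen to limit elimination and 1,2-methyl shift at this neopentylic carbon.

**Compound list**
1 | (R)-(+)-limonene, (4R)-1-methyl-4-(prop-1-en-2-yl)cyclohex-1-ene | CC(=C)[C@@H]1CCC(C)=CC1 | starting material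
2 | (1S,2S,4R)-2-bromo-1-chloro-1-methyl-4-(prop-1-en-2-yl)cyclohexane | CC(=C)[C@@H]1CC[C@](C)(Cl)[C@@H](Br)C1 | intermediate
3 | (1S,2S)-2-bromo-1-chloro-1-methyl-4-(propan-2-ylidene)cyclohexane | CC(C)=C1CC[C@](C)(Cl)[C@@H](Br)C1 | intermediate
4 | pent-3-yn-1-ol | CC#CCCO | starting material
5 | (3Z)-4-(triethylsilyl)pent-3-en-1-ol | CC[Si](CC)(CC)/C(C)=C\CCO | intermediate
6 | (3Z)-4-(triethylsilyl)pent-3-enal | CC[Si](CC)(CC)/C(C)=C\CC=O | intermediate
7 | triethyl{[(6S,8S,9S)-8-bromo-9-chloro-1,1,5,9-tetramethylspiro[5.5]undec-4-en-2-yl]oxy}silane (both C2 epimers) | CC1=CCC(O[Si](CC)(CC)CC)C(C)(C)[C@]12CC[C@](C)(Cl)[C@@H](Br)C2 | intermediate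
8 | (6S,8S,9S)-8-bromo-9-chloro-1,1,5,9-tetramethylspiro[5.5]undec-4-en-2-ol (both C2 epimers) | CC1=CCC(O)C(C)(C)[C@]12CC[C@](C)(Cl)[C@@H](Br)C2 | intermediate
9 | (6S,8S,9S)-8-bromo-9-chloro-1,1,5,9-tetramethylspiro[5.5]undec-4-en-2-one | CC1=CCC(=O)C(C)(C)[C@]12CC[C@](C)(Cl)[C@@H](Br)C2 | intermediate
10 | (2S,6S,8S,9S)-8-bromo-9-chloro-1,1,5,9-tetramethylspiro[5.5]undec-4-en-2-ol | CC1=CC[C@H](O)C(C)(C)[C@]12CC[C@](C)(Cl)[C@@H](Br)C2 | intermediate
11 | (4R,6S,8S,9S)-4,8-dibromo-9-chloro-1,5,5,9-tetramethylspiro[5.5]undec-1-ene | CC1=CC[C@@H](Br)C(C)(C)[C@]12CC[C@](C)(Cl)[C@@H](Br)C2 | target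

Total step count: 8. Longest linear sequence: 6 steps (1, 2, 5, 6, 7, 8).

**Steps most likely to fail**

Step 5 (key step). Three processes could defeat the one-pot annulation. The first C–C bond may form at the ring carbon C6 instead of C5. The C6 cation may lose a proton (ene-type termination), or the vinylsilane may be protodesilylated, before ring closure. The silyl Lewis acid may ionize the tertiary chloride. The fallback makes the two bonds one after the other by known reactions and sets out from 3 and 6. Me2AlCl (1.1 equiv, CH2Cl2, −78 °C) should give the carbonyl-ene adduct (5Z)-2-[(4S,5S)-5-bromo-4-chloro-4-methylcyclohex-1-en-1-yl]-2-methyl-6-(triethylsilyl)hept-5-en-3-ol F1. Here the C4–C5 bond is formed, the hydrogen comes from a ring methylene, and the regiochemistry can be checked and the material purified before the second bond is made. Protonation of the trisubstituted ring alkene of F1 (CF3CO2H, CH2Cl2, −20 °C) should regenerate the C6 cation for the vinylsilane-terminated spirocyclization. The route is rejoined at 8.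

Step 8. Substitution at the neopentylic carbinol carbon may be outrun by elimination towards the conjugated cyclohexadiene or by ionization with a 1,2-methyl shift from C5. The fallback replaces the oxyphosphonium ion by a discrete sulfonate and sets out from 10. Tf2O and 2,6-lutidine (CH2Cl2, −78 °C) should give (2S,6S,8S,9S)-8-bromo-9-chloro-1,1,5,9-tetramethylspiro[5.5]undec-4-en-2-yl trifluoromethanesulfonate F2. Displacement with Bu4NBr in toluene at low temperature (SN2, inversion) rejoins the route at 11.

Step 2. Hydrogen-atom abstraction from the hindered ring methine may be slow, the cobalt hydride may reduce the secondary bromide, or the isomerization may run on into the ring. The fallback builds the tetrasubstituted alkene by cross-coupling and sets out from 2. Ozonolysis (O3, CH2Cl2/MeOH, −78 °C; Me2S) should give 1-[(1R,3S,4S)-3-bromo-4-chloro-4-methylcyclohexyl]ethan-1-one F3. Tf2O with 2,6-di-tert-butyl-4-methylpyridine (CH2Cl2, 0 °C) should give the more substituted enol triflate 1-[(3S,4S)-3-bromo-4-chloro-4-methylcyclohexylidene]ethyl trifluoromethanesulfonate F4. Negishi coupling with MeZnCl and Pd(PPh3)4 (THF, 50 °C) rejoins the route at 3.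

**Further compounds**
F1 | step 5 | (5Z)-2-[(4S,5S)-5-bromo-4-chloro-4-methylcyclohex-1-en-1-yl]-2-methyl-6-(triethylsilyl)hept-5-en-3-ol (both C3 epimers) | CC[Si](CC)(CC)/C(C)=C\CC(O)C(C)(C)C1=CC[C@](C)(Cl)[C@@H](Br)C1
F2 | step 8 | (2S,6S,8S,9S)-8-bromo-9-chloro-1,1,5,9-tetramethylspiro[5.5]undec-4-en-2-yl trifluoromethanesulfonate | CC1=CC[C@H](OS(=O)(=O)C(F)(F)F)C(C)(C)[C@]12CC[C@](C)(Cl)[C@@H](Br)C2
F3 | step 2 | 1-[(1R,3S,4S)-3-bromo-4-chloro-4-methylcyclohexyl]ethan-1-one | CC(=O)[C@@H]1CC[C@](C)(Cl)[C@@H](Br)C1
F4 | step 2 | 1-[(3S,4S)-3-bromo-4-chloro-4-methylcyclohexylidene]ethyl trifluoromethanesulfonate | CC(OS(=O)(=O)C(F)(F)F)=C1CC[C@](C)(Cl)[C@@H](Br)C1
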